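Slowness is the first thing the runs show: in the eta run J, the substrate, still stood at 90.1% after 8.00 h. J reacts with the reagent Z to give the product L and the by-product D. D may speed that step, L may pass on to X, and Z may pass reversibly into Q.

| setting | beta | epsilon | eta | north | east | west |
|---|---|---|---|---|---|---|
| J | 0.30 M | 0.30 M | 0.15 M | 0.30 M | 0.30 M | 0.30 M |
| Z | 0.16 M | 0.63 M | 0.315 M | 0.315 M | 0.315 M | 0.315 M |
| temperature | 75 °C | 90 °C | 75 °C | 80 °C | 90 °C | 100 °C |
| remark | run made earlier | run made earlier | run made earlier |  |  |  |
| time |  |  |  | 8.0 h | 8.0 h | 8.0 h |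

| run | time / h | L / % | J / % | X / % |
|---|---|---|---|---|
| beta | 1.00 | 1.4 | 100.1 | 0 |
| beta | 3.00 | 1.9 | 98.4 | 1.2 |
| beta | 5.00 | 2.5 | 98.0 | 0.5 |
| beta | 8.00 | 5.0 | 95.4 | 0.2 |
| epsilon | 1.33 | 12.2 | 87.4 | 0 |
| epsilon | 2.50 | 26.5 | 71.6 | 2.5 |
| epsilon | 4.00 | 47.2 | 47.7 | 4.9 |
| epsilon | 5.00 | 56.4 | 35.5 | 8.9 |
| eta | 2.00 | 2.5 | 97.5 | 0.1 |
| eta | 4.00 | 4.9 | 95.5 | 0 |
| eta | 6.00 | 5.6 | 92.8 | 0.7 |
| eta | 8.00 | 9.3 | 90.1 | 0.1 |

(readings scatter by 0.5 percentage points)

- what may be going on: J + Z + D -> L + 2 D; J + Z -> L + D; Z <-> Q; L -> X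

* which of these there is most of at the end, counted by the J in it, north (J / X / L)
* which of these there is most of at the end, counted by the J in it, east (J / X / L)
* which of these there is most of at the end, counted by the J in it, west (J / X / L)
* amount of the one of these that there is most of at the end, in percent of the J charged, north
* amount of the one of these that there is most of at the end, in percent of the J charged, east
* amount of the one of these that there is most of at the end, in percent of the J charged, west

I reckoned the hottest flask, west, by a chain. The fall of J in eta, as a logarithm divided by time and Z, gave a rate constant k of 0.0414 L mol⁻¹ h⁻¹ at 75 °C. The first reading of the epsilon run gave 0.161 L mol⁻¹ h⁻¹ at 90 °C, a rise by 3.89, which I took as the effect of temperature, though the charges differed too. Carrying that pace on to 100 °C gave 0.397 L mol⁻¹ h⁻¹.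

Next came the margin, the charge of Z less the charge of J: 0.0150 M. It is far smaller than the charge of J, so I let J and Z fall together, and the fraction of J left was then one over one plus k times the charge of J times time. That gave 51.2% for west, more than the part reacted, so I committed to J there.

The weak link was treating Z as free. Written properly, in concentrations, J left equals Z left plus Q less the margin, so J stands above free Z by whatever Q exceeds the margin. Against this, the k read from the last interval of epsilon was 0.624 L mol⁻¹ h⁻¹, above the first reading there, and a larger k in my formula gives less J. Z was not among the readings, so I put no size on Q and kept my figure.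

The forecast gave J at 81% in north, J at 57% in east, and L at 38% (32% to 47%) in west, where I had J, and said of west: “This is a close call; L is slightly favoured.”

The flasks gave J at 80.6% in north, J at 59.1% in east, and J at 46.2% in west, with L at 25.1% and X at 28.7% there.

    J + Z + D → L + 2 D (k = 2.10 L² mol⁻² h⁻¹, Ea = 75.0 kJ mol⁻¹)
    J + Z → L + D (k = 0.0470 L mol⁻¹ h⁻¹, Ea = 73.0 kJ mol⁻¹)
    Z ⇌ Q (K = 23.0, k = 0.0110 h⁻¹, Ea = 128 kJ mol⁻¹, ΔH = −8.00 kJ mol⁻¹)
    L → X (k = 0.0230 h⁻¹, Ea = 111 kJ mol⁻¹)
    (constants at 80 °C)

In west at 8.00 h, Z stood at 10.4% of its charge and Q at 0.121 M, and the balance with the margin gives 46.2% of the J charged. The neighbouring flask is west read at 15 h. There Z, the limiting reagent, stood at 1.78% of its charge and Q at 0.127 M, so the same balance gives 39.3%. That flask held J at 39.3%, L at 10.7% and X, now the largest share, at 50.0%.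

The earlier runs and the new flask are calculated on assumed constants; noise was put on by code.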